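**Reading the runs.** I decided to read both runs as millimolar of target made per minute, not as percent of the charge. The flask is stirred at constant volume, with the solid substrate charged undissolved.

| flask | solid substrate | remark | time |
|---|---|---|---|
| red | 10 mM | run made earlier |  |
| amber | 15 mM | run made earlier |  |
| flask | 20 mM |  | 12 min |

| run | time / min | target / % |
|---|---|---|
| red | 1.50 | 1.4 |
| red | 3.00 | 2.9 |
| red | 5.00 | 5.3 |
| red | 6.00 | 6.0 |
| red | 8.00 | 6.9 |
| red | 10.0 | 8.2 |
| amber | 0.833 | 0.4 |
| amber | 1.33 | 0.8 |
| amber | 2.00 | 1.2 |
| amber | 4.00 | 2.2 |
| amber | 6.00 | 2.7 |
| amber | 10.0 | 5.6 |

(each reading ± 0.5 percentage points)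

- solid substrate is a solid; its amount is given per volume of the solution
- steps that have been proposed: solid substrate <-> starting material; starting material <-> target; isomer of the product <-> starting material; target <-> isomer of the product
- at the start none of the solid substrate is in solution

- midnight: doubling the dissolution coefficient of the solid substrate, all else as stated
- spring: doubling the solubility of the solid substrate, all else as stated

- the target standing at 12 min, as a percentage of the solid substrate charged
- the change that raises the amount of target at 12 min, in percent of the solid substrate charged most ("none" if none brings more than 2 percentage points) (midnight / spring / none)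
- amount of target at 12 min, in percent of the solid substrate charged, after spring

I divided the target concentration at the last reading by its time. As a reading, the red run gives 0.0820 mM min⁻¹, and I called this figure F, the feed rate. The amber run gives 0.0840 mM min⁻¹. Scatter moves the red figure by 0.00500 mM min⁻¹, so the two agree. Over these runs, target formed pseudo-zero-order in the solid charged.

**On arrival.** I carried F to the flask, where it gives 0.984 mM of target at 12 min, or 4.92% of the charge. Leave the charge alone: the amber run held more solid than the red run, yet it gave about the same F.

**The forecast.** It gave 4.9%, chose spring, and put that change at 9.5%, holding that “the rate does not depend on the solid charged”.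

**The flask.** The flask gave 4.74%, and spring led with 4.7 percentage points against 3 points for midnight, reaching 9.47%.

    solid substrate ⇌ starting material, rate k1*(cs1 - [starting material]) while solid is left; crystals form when [starting material] > cs1 (solubility = 3.00 mM, k = 0.0850 min⁻¹)
    starting material ⇌ target (K = 0.950, k = 0.930 min⁻¹)
    isomer of the product ⇌ starting material (k = 0.100 min⁻¹)
    target ⇌ isomer of the product (K = 0.670, k = 0.0370 min⁻¹)

The flask's own F was 0.0789 mM min⁻¹. A much later reading is what parts the reckoning from the flask. The neighbouring flask is the same flask read at 50 min, where F gives 20.5%, but it held 11.3%, an average F of 0.0451 mM min⁻¹, with 82% of the charge still there as solid or dissolved.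

All runs are calculated on assumed constants.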